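**Plan**

- Cuts, in order: (a) the ketone C3–C4 bond of the side chain (serine Weinreb amide plus a 10-furyldecyl Grignard reagent); (b) both C–O bonds of the furan; (c) the central C5–C6 bond of the diene so revealed; (d) the propargylic C–C bond of the long arm.
- Enabling feature: the furan oxygen lies between C2 (propyl) and C5 (C10 chain), and C3 and C4 each carry a methyl. The ring therefore equals an (E,E)-1,4-dialkyl-2,3-dimethylbuta-1,3-diene plus one oxygen atom, which O2 can deliver by [4+2] addition and collapse of the peroxide.
- Forward: two 2-alkynes (hex-2-yne; 13-chlorotridec-2-yne from propyne and 1-bromo-10-chlorodecane) are hydrozirconated and joined by Negishi coupling. Photooxygenation, O–O cleavage and dehydration close the furan, the only ring. The untouched ω-chloride becomes the Grignard reagent that is acylated by the serine amide, and desilylation ends the route.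
- Stereochemistry: the single (S) centre is bought as methyl L-serinate and never passes through an activated acyl derivative. The E,E diene geometry comes from syn hydrozirconation and stereoretentive coupling.

Key step: step 4

Remark (assumption): the long arm is carried with a terminal chloride instead of a protected alcohol. The C–Cl bond should be inert to acetylide alkylation at the bromide, Cp2Zr(H)Cl, zerovalent palladium, singlet oxygen, DBU and TsOH, and it is itself the Grignard precursor. Furan 16 and all later compounds are handled under argon with exclusion of light.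

**Route**

Step 1
Reactants: 1 hex-2-yne
Product: 3 (2E)-2-iodohex-2-ene, via (E)-hex-2-en-2-ylzirconocene chloride 2 (not isolated)
Conditions: Cp2Zr(H)Cl (1.5 equiv), THF, 50 °C; then I2, THF, 0 °C
Reagents that add atoms: iodine, II
Why: Syn hydrozirconation of the internal alkyne places H and Zr cis, heating with excess Cp2Zr(H)Cl equilibrates the regioisomeric alkenylzirconiums toward the one with zirconium on the less hindered, methyl-bearing carbon, and iodinolysis of the C–Zr bond with retention then fixes the E trisubstituted iodoalkene (hydrozirconation–iodination).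

Step 2
Reactants: 4 propyne; 5 1-bromo-10-chlorodecane
Product: 7 13-chlorotridec-2-yne, via prop-1-yn-1-yllithium 6 (not isolated)
Conditions: n-BuLi, THF, −78 °C; then 5, DMPU, −78 °C to rt
Reagents that add atoms: none
Why: SN2 alkylation of a lithium acetylide in THF/DMPU, in which the primary bromide is displaced much faster than the primary chloride, so the ω-chloride is kept as the later Grignard handle.

Step 3
Reactants: 7 13-chlorotridec-2-yne; 3 (2E)-2-iodohex-2-ene
Product: 10 (4E,6E)-17-chloro-5,6-dimethylheptadeca-4,6-diene, via (E)-13-chlorotridec-2-en-2-ylzirconocene chloride 8 (not isolated), via (E)-13-chlorotridec-2-en-2-ylzinc chloride 9 (not isolated)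
Conditions: Cp2Zr(H)Cl (1.2 equiv), THF, 50 °C; ZnCl2 (1.2 equiv), THF, 0 °C; then 3 (1.3 equiv), Pd(PPh3)4 (5 mol %), rt to 45 °C
Reagents that add atoms: none
Why: Regioselective syn hydrozirconation as in step 1, transmetalation from zirconium to zinc, which is what lets α-branched alkenylmetals pass on to palladium, and Negishi coupling with Pd(PPh3)4, whose oxidative addition and reductive elimination retain both alkene geometries and leave the primary chloride untouched, should give the E,E diene.

Step 4
Reactants: 10 (4E,6E)-17-chloro-5,6-dimethylheptadeca-4,6-diene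
Product: 16 2-(10-chlorodecyl)-3,4-dimethyl-5-propylfuran, via cis-dioxine 11 (not isolated), via 4-oxo hydroxyenone 12 (not isolated), via 7-oxo hydroxyenone 13 (not isolated), via 2-propyl dihydrofuranol 14 (not isolated), via 2-chlorodecyl dihydrofuranol 15 (not isolated)
Conditions: O2, tetraphenylporphyrin (cat.), visible light, CH2Cl2, −78 °C; Ar purge, dark; DBU (0.3 equiv), 0 °C to rt; then TsOH·H2O (0.5 equiv), rt
Reagents that add atoms: dioxygen, O=O
Why: Sensitised singlet oxygen adds suprafacially to C4 and C7 of the s-cis conformer of diene 10 in a [4+2] cycloaddition, the known photooxygenation of 1,3-dienes to 3,6-dihydro-1,2-dioxines, and so closes the six-membered peroxide ring of 11 with the two alkyl groups cis. Once light and O2 are removed, DBU abstracts one of the two O–C–H hydrogens and the O–O bond breaks (Kornblum–DeLaMare rearrangement) to the (Z)-γ-hydroxyenones 12 and 13, whose Z geometry is inherited from the ring. Each hydroxyl then adds to its ketone in a 5-exo-trig closure to the 2,5-dihydrofuran-2-ols 14 and 15, and acid-catalysed loss of water aromatises both to the single furan 16, so that both ring C–O bonds come from one oxygen atom of O2. No stereocentre is left in 16; the two transient centres of 11 are set cis by the concerted addition and are erased. The step needs the [4+2] addition to outrun the ene reaction at the allylic CH3 and CH2 groups: the vicinal methyls destabilise the s-trans conformer, the E,E geometry leaves only hydrogens inside the s-cis diene, and −78 °C keeps peroxide 11 intact and is expected to help the cycloaddition compete. Because 16 is itself a singlet-oxygen acceptor, it is generated only after the lamp is off and the solution has been purged.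

Step 5
Reactants: 17 methyl L-serinate hydrochloride
Product: 18 methyl N-acetyl-L-serinate
Conditions: Ac2O (1.0 equiv), Et3N (2.1 equiv), CH2Cl2, 0 °C
Reagents that add atoms: acetic anhydride, CC(=O)OC(C)=O
Why: Chemoselective N-acylation, since the amine freed by Et3N is far more nucleophilic than the primary hydroxyl toward one equivalent of anhydride at 0 °C, and the stereocentre is not involved.

Step 6
Reactants: 18 methyl N-acetyl-L-serinate
Product: 19 methyl N-acetyl-O-(tert-butyldimethylsilyl)-L-serinate
Conditions: TBSCl, imidazole, DMF, rt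
Reagents that add atoms: tert-butyldimethylsilyl chloride, CC(C)(C)[Si](C)(C)Cl
Why: Imidazole-promoted silylation of a primary alcohol, giving an ether that masks the hydroxyl proton during the two organomagnesium steps and withstands them.

Step 7
Reactants: 19 methyl N-acetyl-O-(tert-butyldimethylsilyl)-L-serinate
Product: 22 (2S)-2-acetamido-3-[(tert-butyldimethylsilyl)oxy]-N-methoxy-N-methylpropanamide, via N-chloromagnesio ester 20 (not isolated), via N-chloromagnesio Weinreb amide 21 (not isolated)
Conditions: MeNHOMe·HCl (1.6 equiv), iPrMgCl (4.2 equiv), THF, −20 °C; aq NH4Cl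
Reagents that add atoms: N,O-dimethylhydroxylamine hydrochloride, Cl.CNOC
Why: Direct aminolysis of the methyl ester by the chloromagnesium amide of N,O-dimethylhydroxylamine (Weinreb amide formation from an ester), which needs no activated carboxyl derivative and so avoids the oxazolone route by which N-acyl amino acids racemise, while prior N-magnesiation of the acetamide (20) guards the α-hydrogen.

Step 8
Reactants: 16 2-(10-chlorodecyl)-3,4-dimethyl-5-propylfuran; 22 (2S)-2-acetamido-3-[(tert-butyldimethylsilyl)oxy]-N-methoxy-N-methylpropanamide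
Product: 26 N-[(2S)-1-[(tert-butyldimethylsilyl)oxy]-13-(3,4-dimethyl-5-propylfuran-2-yl)-3-oxotridecan-2-yl]acetamide, via furyldecylmagnesium chloride 23 (not isolated), via N-bromomagnesio Weinreb amide 24 (not isolated), via tetrahedral magnesium adduct 25 (not isolated)
Conditions: 16, Mg turnings (I2 crystal), THF, reflux; separately 22 (1.3 equiv), iPrMgBr (1.25 equiv), THF, −20 °C; combine, −20 to 0 °C; aq NH4Cl, 0 °C
Reagents that add atoms: none
Why: Weinreb ketone synthesis in which the hindered iPrMgBr, which does not add to the amide carbonyl at −20 °C, first removes the acetamide N–H of the purified amide so that no furyldecyl Grignard reagent is wasted and the α-hydrogen is shielded by the amidate 24, the Grignard reagent 23 formed by magnesium insertion into the primary chloride then adds once because the N-methoxy chelate 25 persists until the quench, and the (S) centre is carried through unchanged.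

Step 9
Reactants: 26 N-[(2S)-1-[(tert-butyldimethylsilyl)oxy]-13-(3,4-dimethyl-5-propylfuran-2-yl)-3-oxotridecan-2-yl]acetamide
Product: 27 N-[(2S)-13-(3,4-dimethyl-5-propylfuran-2-yl)-1-hydroxy-3-oxotridecan-2-yl]acetamide
Conditions: HF·pyridine, pyridine, THF, 0 °C to rt
Reagents that add atoms: none
Why: Fluoride-driven cleavage of the Si–O bond under buffered, faintly acidic conditions, chosen because they avoid the base-induced epimerisation or β-elimination open to a β-hydroxy-α-acetamido ketone and are tolerated by the tetraalkylfuran.

**Compound list**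

1 | hex-2-yne | CC#CCCC | starting material
2 | chlorobis(cyclopentadienyl)[(2E)-hex-2-en-2-yl]zirconium (cyclopentadienyl rings written σ-bound in the SMILES) | CCC/C=C(C)/[Zr](Cl)(C1C=CC=C1)C1C=CC=C1 | intermediate (not isolated)
3 | (2E)-2-iodohex-2-ene | CCC/C=C(C)/I | intermediate
4 | propyne | CC#C | starting material
5 | 1-bromo-10-chlorodecane | BrCCCCCCCCCCCl | starting material
6 | prop-1-yn-1-yllithium | CC#C[Li] | intermediate (not isolated)
7 | 13-chlorotridec-2-yne | CC#CCCCCCCCCCCCl | intermediate
8 | chlorobis(cyclopentadienyl)[(2E)-13-chlorotridec-2-en-2-yl]zirconium (cyclopentadienyl rings written σ-bound in the SMILES) | ClCCCCCCCCCC/C=C(C)/[Zr](Cl)(C1C=CC=C1)C1C=CC=C1 | intermediate (not isolated)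
9 | chloro[(2E)-13-chlorotridec-2-en-2-yl]zinc | ClCCCCCCCCCC/C=C(C)/[Zn]Cl | intermediate (not isolated)
10 | (4E,6E)-17-chloro-5,6-dimethylheptadeca-4,6-diene | CCC/C=C(C)/C(C)=C/CCCCCCCCCCCl | intermediate
11 | cis-3-(10-chlorodecyl)-4,5-dimethyl-6-propyl-3,6-dihydro-1,2-dioxine (racemic, relative configuration shown) | CCC[C@H]1OO[C@@H](CCCCCCCCCCCl)C(C)=C1C | intermediate (not isolated)
12 | (5Z)-17-chloro-7-hydroxy-5,6-dimethylheptadec-5-en-4-one (racemic) | CCCC(=O)/C(C)=C(C)\C(O)CCCCCCCCCCCl | intermediate (not isolated)
13 | (5Z)-17-chloro-4-hydroxy-5,6-dimethylheptadec-5-en-7-one (racemic) | CCCC(O)/C(C)=C(C)\C(=O)CCCCCCCCCCCl | intermediate (not isolated)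
14 | 5-(10-chlorodecyl)-3,4-dimethyl-2-propyl-2,5-dihydrofuran-2-ol (diastereomer mixture) | CCCC1(O)OC(CCCCCCCCCCCl)C(C)=C1C | intermediate (not isolated)
15 | 2-(10-chlorodecyl)-3,4-dimethyl-5-propyl-2,5-dihydrofuran-2-ol (diastereomer mixture) | CCCC1OC(O)(CCCCCCCCCCCl)C(C)=C1C | intermediate (not isolated)
16 | 2-(10-chlorodecyl)-3,4-dimethyl-5-propylfuran | CCCc1oc(CCCCCCCCCCCl)c(C)c1C | intermediate
17 | methyl L-serinate hydrochloride | Cl.N[C@@H](CO)C(=O)OC | starting material
18 | methyl N-acetyl-L-serinate | CC(=O)N[C@@H](CO)C(=O)OC | intermediate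
19 | methyl N-acetyl-O-(tert-butyldimethylsilyl)-L-serinate | CC(=O)N[C@@H](CO[Si](C)(C)C(C)(C)C)C(=O)OC | intermediate
20 | N-chloromagnesio derivative of ester 19 | CC(=O)N([Mg]Cl)[C@@H](CO[Si](C)(C)C(C)(C)C)C(=O)OC | intermediate (not isolated)
21 | N-chloromagnesio derivative of Weinreb amide 22 | CC(=O)N([Mg]Cl)[C@@H](CO[Si](C)(C)C(C)(C)C)C(=O)N(C)OC | intermediate (not isolated)
22 | (2S)-2-acetamido-3-[(tert-butyldimethylsilyl)oxy]-N-methoxy-N-methylpropanamide | CC(=O)N[C@@H](CO[Si](C)(C)C(C)(C)C)C(=O)N(C)OC | intermediate
23 | [10-(3,4-dimethyl-5-propylfuran-2-yl)decyl]magnesium chloride | CCCc1oc(CCCCCCCCCC[Mg]Cl)c(C)c1C | intermediate (not isolated)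
24 | N-bromomagnesio derivative of Weinreb amide 22 | CC(=O)N([Mg]Br)[C@@H](CO[Si](C)(C)C(C)(C)C)C(=O)N(C)OC | intermediate (not isolated)
25 | chloromagnesium alkoxide of the N-methoxy-N-methyl hemiaminal formed from 24 and 23 (N-bromomagnesio acetamide; new carbinol centre unassigned) | CCCc1oc(CCCCCCCCCCC(O[Mg]Cl)(N(C)OC)[C@H](CO[Si](C)(C)C(C)(C)C)N([Mg]Br)C(C)=O)c(C)c1C | intermediate (not isolated)
26 | N-[(2S)-1-[(tert-butyldimethylsilyl)oxy]-13-(3,4-dimethyl-5-propylfuran-2-yl)-3-oxotridecan-2-yl]acetamide | CCCc1oc(CCCCCCCCCCC(=O)[C@H](CO[Si](C)(C)C(C)(C)C)NC(C)=O)c(C)c1C | intermediate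
27 | N-[(2S)-13-(3,4-dimethyl-5-propylfuran-2-yl)-1-hydroxy-3-oxotridecan-2-yl]acetamide | CCCc1oc(CCCCCCCCCCC(=O)[C@H](CO)NC(C)=O)c(C)c1C | target

**Step count and risks**

Total step count: 9. Longest linear sequence: 5 steps (steps 2, 3, 4, 8, 9 from propyne and 1-bromo-10-chlorodecane; equally steps 5 to 9 from the serine ester).

Steps most likely to fail:

1. Step 4. The ene hydroperoxidation at the allylic methyl and methylene groups may outcompete the [4+2] addition, and the furan may be re-oxidised if light and oxygen are not fully removed before the base is added. The fallback builds the furan without any diene or peroxide; it sets out from 5 and comes back to the route at 16. Purchased 3,4-dimethylfuran would be lithiated at an α-position (n-BuLi, THF, 0 °C) to (3,4-dimethylfuran-2-yl)lithium F1 and alkylated with 1-iodopropane to 3,4-dimethyl-2-propylfuran F2. A second lithiation at the remaining α-position would give (3,4-dimethyl-5-propylfuran-2-yl)lithium F3, which displaces the bromide of 5 in THF/DMPU to give 16.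

2. Step 3. The regiochemical equilibration of the alkenylzirconium may stay incomplete, and the union of two α-branched alkenyl partners may be slow, with homocoupling and hydrodeiodination of 3 by residual Zr–H. The fallback fixes the second methyl group by carbometalation instead and joins the long arm through an sp3 carbon; it sets out from 3 (and uses 5) and comes back at 10. Sonogashira coupling of 3 with ethynyltrimethylsilane (Pd(PPh3)2Cl2, CuI, Et3N) would give trimethyl[(3E)-3-methylhept-3-en-1-yn-1-yl]silane F4, and K2CO3 in MeOH would free (3E)-3-methylhept-3-en-1-yne F5. Zirconium-catalysed methylalumination (AlMe3, Cp2ZrCl2 cat., CH2Cl2) would give [(1E,3E)-2,3-dimethylhepta-1,3-dien-1-yl]dimethylalane F6, and iodinolysis would give (1E,3E)-1-iodo-2,3-dimethylhepta-1,3-diene F7. Zinc insertion into the C–Br bond of 5 (Zn dust, LiCl, THF) would give (10-chlorodecyl)zinc bromide F8, and Negishi coupling of F8 with F7 (Pd(dppf)Cl2 cat., THF) would give 10.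

3. Step 8. Wurtz coupling during magnesium insertion, sluggish addition to the N-magnesiated amide, and erosion of the α-stereocentre by enolisation of the acetamido ketone at the quench are the likely failure processes. The fallback forms the same ketone bond under neutral conditions; it sets out from 19 and 16 and comes back at 26. Ester 19 would be converted with AlMe3/EtSH (CH2Cl2, 0 °C to rt) to S-ethyl (2S)-2-acetamido-3-[(tert-butyldimethylsilyl)oxy]propanethioate F9. Chloride 16 would be exchanged (NaI, butan-2-one, reflux; Finkelstein reaction) to 2-(10-iododecyl)-3,4-dimethyl-5-propylfuran F10, and activated zinc dust in THF would insert to give [10-(3,4-dimethyl-5-propylfuran-2-yl)decyl]zinc iodide F11. Fukuyama coupling of F11 with F9 (Pd(PPh3)2Cl2 cat., THF/toluene, rt) would give 26.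

**Further compounds**

F1 | step 4 | (3,4-dimethylfuran-2-yl)lithium | [Li]c1occ(C)c1C
F2 | step 4 | 3,4-dimethyl-2-propylfuran | CCCc1occ(C)c1C
F3 | step 4 | (3,4-dimethyl-5-propylfuran-2-yl)lithium | CCCc1oc([Li])c(C)c1C
F4 | step 3 | trimethyl[(3E)-3-methylhept-3-en-1-yn-1-yl]silane | CCC/C=C(C)/C#C[Si](C)(C)C
F5 | step 3 | (3E)-3-methylhept-3-en-1-yne | CCC/C=C(C)/C#C
F6 | step 3 | [(1E,3E)-2,3-dimethylhepta-1,3-dien-1-yl]dimethylalane | CCC/C=C(C)/C(C)=C/[Al](C)C
F7 | step 3 | (1E,3E)-1-iodo-2,3-dimethylhepta-1,3-diene | CCC/C=C(C)/C(C)=C/I
F8 | step 3 | (10-chlorodecyl)zinc bromide | ClCCCCCCCCCC[Zn]Br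
F9 | step 8 | S-ethyl (2S)-2-acetamido-3-[(tert-butyldimethylsilyl)oxy]propanethioate | CCSC(=O)[C@H](CO[Si](C)(C)C(C)(C)C)NC(C)=O
F10 | step 8 | 2-(10-iododecyl)-3,4-dimethyl-5-propylfuran | CCCc1oc(CCCCCCCCCCI)c(C)c1C
F11 | step 8 | [10-(3,4-dimethyl-5-propylfuran-2-yl)decyl]zinc iodide | CCCc1oc(CCCCCCCCCC[Zn]I)c(C)c1C
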